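**Retrosynthetic overview** (ring positions C1–C14 as in the target; C1 is the stereocentre)
1. Target 21 ⇐ ester 20 by reduction; the only ring, the 14-membered carbocycle, is closed in the penultimate step by intramolecular HWE at C3=C4 of 19.
2. 19 ⇐ enal 13 + α-branched alkenylboronic acid 18 by an iminium-catalysed enantioselective conjugate alkenylation, which sets the single stereocentre (C1, R).
3. 13 ⇐ terminal alkene 12 by cross-metathesis with crotonaldehyde; 12 ⇐ homoallylic iodide 9 + triethyl phosphonoacetate 10.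
4. 9 ⇐ neryl acetate 1 (Z-olefin bought in) by ω-hydroxylation (sets the E-olefin), bromination, allyl coupling and a one-carbon homologation.
5. 18 ⇐ 6-methylhept-5-en-2-one 14 by Shapiro reaction and borylation.

Assumption: the catalyst Cat* = 5-(2-hydroxybenzyl)-2,2,3-trimethylimidazolidin-4-one (one enantiomer, drawn without its configuration), CN1C(=O)C(Cc2ccccc2O)NC1(C)C, is made separately and not counted, and 12, 13 and 19 are carried as 1:1 mixtures at the phosphonate-bearing carbon, which becomes sp2 in step 12.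

**Step 1**
Reactants: 1 neryl acetate, (2Z)-3,7-dimethylocta-2,6-dien-1-yl acetate
Product: 2 (2Z,6E)-8-hydroxy-3,7-dimethylocta-2,6-dien-1-yl acetate
Conditions: SeO2 (0.1 equiv), t-BuOOH (3 equiv), salicylic acid (0.1 equiv), CH2Cl2, 0 °C → rt
Reagents that add atoms: tert-butyl hydroperoxide, CC(C)(C)OO
Why: Catalytic SeO2/t-BuOOH allylic oxidation (ene/[2,3] sequence) hydroxylates the (E)-methyl of the electron-rich terminal olefin, while the allylic acetate deactivates the 2,3-olefin and its Z geometry is untouched.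

**Step 2**
Reactants: 2 (2Z,6E)-8-hydroxy-3,7-dimethylocta-2,6-dien-1-yl acetate
Product: 3 (2Z,6E)-8-bromo-3,7-dimethylocta-2,6-dien-1-yl acetate
Conditions: CBr4, PPh3, CH2Cl2, 0 °C
Reagents that add atoms: carbon tetrabromide, BrC(Br)(Br)Br
Why: Appel bromination of a primary allylic alcohol under neutral conditions keeps the acetate and both olefin geometries.

**Step 3**
Reactants: 3 (2Z,6E)-8-bromo-3,7-dimethylocta-2,6-dien-1-yl acetate
Product: 5 (2Z,6E)-3,7-dimethylundeca-2,6,10-trien-1-ol, via coupled acetate 4 (not isolated)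
Conditions: allylMgCl (1.2 equiv), Li2CuCl4 (3 mol%), THF, −78 °C; then allylMgCl (2.5 equiv), −78 → 0 °C; aq. NH4Cl
Reagents that add atoms: allylmagnesium chloride, C=CC[Mg]Cl
Why: Copper-catalysed α-selective (SN2) Grignard coupling with the primary allylic bromide keeps the 6E olefin, and the surplus Grignard reagent then removes the acetate by double addition to the ester, so both orders of events converge on 5.

**Step 4**
Reactants: 5 (2Z,6E)-3,7-dimethylundeca-2,6,10-trien-1-ol
Product: 6 (2Z,6E)-1-bromo-3,7-dimethylundeca-2,6,10-triene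
Conditions: PBr3 (0.4 equiv), pyridine (cat.), Et2O, −10 °C
Reagents that add atoms: phosphorus tribromide, BrP(Br)Br
Why: Low-temperature PBr3 bromination of a primary allylic alcohol (SN2 on the phosphite ester) proceeds, as for nerol itself, without loss of the Z geometry.

**Step 5**
Reactants: 6 (2Z,6E)-1-bromo-3,7-dimethylundeca-2,6,10-triene
Product: 7 [(3Z,7E)-4,8-dimethyldodeca-3,7,11-trien-1-yl](phenyl)sulfane
Conditions: PhSCH3, n-BuLi, DABCO, THF, 0 °C; then 6, −78 °C → rt
Reagents that add atoms: thioanisole, CSc1ccccc1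
Why: SN2 alkylation of (phenylthio)methyllithium by the primary allylic bromide adds the one missing carbon (first half of a Corey–Jautelat homologation).

**Step 6**
Reactants: 7 [(3Z,7E)-4,8-dimethyldodeca-3,7,11-trien-1-yl](phenyl)sulfane
Product: 9 (3Z,7E)-1-iodo-4,8-dimethyldodeca-3,7,11-triene, via S-methylsulfonium iodide 8 (not isolated)
Conditions: MeI (excess), NaI, DMF, 75 °C
Reagents that add atoms: iodomethane, CI
Why: S-Methylation gives a sulfonium salt that iodide opens at the primary carbon (second half of the Corey–Jautelat homologation), turning CH2SPh into CH2I without touching the olefins.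

**Step 7**
Reactants: 9 (3Z,7E)-1-iodo-4,8-dimethyldodeca-3,7,11-triene; 10 triethyl phosphonoacetate
Product: 12 ethyl (5Z,9E)-2-(diethoxyphosphoryl)-6,10-dimethyltetradeca-5,9,13-trienoate, via sodium phosphonoacetate 11 (not isolated)
Conditions: 10 (2.5 equiv), NaH (2.4 equiv), THF–DMF, 0 °C; then 9, 55 °C
Reagents that add atoms: none
Why: SN2 C-alkylation of the soft phosphonoacetate anion by a primary iodide (the excess of anion suppresses dialkylation) gives the α-substituted HWE reagent.

**Step 8**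
Reactants: 12 ethyl (5Z,9E)-2-(diethoxyphosphoryl)-6,10-dimethyltetradeca-5,9,13-trienoate
Product: 13 ethyl (5Z,9E,13E)-2-(diethoxyphosphoryl)-6,10-dimethyl-15-oxopentadeca-5,9,13-trienoate
Conditions: crotonaldehyde (5 equiv), Hoveyda–Grubbs II (3 mol%), CH2Cl2, 40 °C
Reagents that add atoms: (E)-crotonaldehyde, C/C=C/C=O
Why: Olefin cross-metathesis of the monosubstituted terminal alkene with crotonaldehyde gives the (E)-enal, while the trisubstituted olefins do not react with the catalyst under these conditions.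

**Step 9**
Reactants: 14 6-methylhept-5-en-2-one
Product: 15 N'-[(2E)-6-methylhept-5-en-2-ylidene]-2,4,6-tri(propan-2-yl)benzenesulfonohydrazide
Conditions: 2,4,6-triisopropylbenzenesulfonohydrazide, MeOH, HCl (cat.), rt
Reagents that add atoms: 2,4,6-triisopropylbenzenesulfonohydrazide, NNS(=O)(=O)c1c(C(C)C)cc(C(C)C)cc1C(C)C
Why: Acid-catalysed hydrazone condensation gives the E-hydrazone, with the sulfonamide syn to the methyl group.

**Step 10**
Reactants: 15 N'-[(2E)-6-methylhept-5-en-2-ylidene]-2,4,6-tri(propan-2-yl)benzenesulfonohydrazide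
Product: 18 (6-methylhepta-1,5-dien-2-yl)boronic acid, via alkenyllithium 16 (not isolated), via lithium triisopropoxyborate 17 (not isolated)
Conditions: n-BuLi (2.2 equiv), THF–TMEDA, −78 → 0 °C; B(OiPr)3, −78 °C → rt; aq. HCl to pH 5
Reagents that add atoms: triisopropyl borate, CC(C)OB(OC(C)C)OC(C)C; water, O
Why: Shapiro reaction (dianion formation at the methyl group syn to the sulfonamide, then loss of sulfinate and N2) gives the 2-lithio-1-alkene, which is borylated and hydrolysed.

**Step 11**
Reactants: 13 ethyl (5Z,9E,13E)-2-(diethoxyphosphoryl)-6,10-dimethyl-15-oxopentadeca-5,9,13-trienoate; 18 (6-methylhepta-1,5-dien-2-yl)boronic acid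
Product: 19 ethyl (5Z,9E,13R)-2-(diethoxyphosphoryl)-6,10-dimethyl-13-(6-methylhepta-1,5-dien-2-yl)-15-oxopentadeca-5,9-dienoate
Conditions: Cat* (20 mol%, of the hand that delivers the drawn product), PhCO2H (20 mol%), 18 (1.5 equiv), H2O (2 equiv), toluene, 0 → 23 °C
Reagents that add atoms: none
Why: Proposed new method: catalyst-tethered boronate delivery in iminium catalysis – the imidazolidinone condenses with 13 to the (E)-iminium (enal chain held on the C5 side by the gem-dimethyl group), its ortho-phenol, which in the appropriate enantiomer lies over the Re face of C-β, binds 18 as an aryloxy-boronate "ate" complex, and this complex hands the α-branched alkenyl group to C-β in an intramolecular Petasis-type 1,4-transfer (about 11-membered cyclic transition state), after which enamine hydrolysis releases 19, B(OH)3 and the catalyst; because free alkenylboronic acids do not add to iminium ions there should be no untethered background, so the face that carries the arm alone fixes 13R; closest known reaction type: the iminium-catalysed conjugate addition of alkenylboronic acids to 2-hydroxycinnamaldehydes and γ-hydroxy enals, in which the boron-binding hydroxyl sits on the substrate (here it is moved onto the catalyst, which opens the reaction to a plain aliphatic enal and a 1,1-disubstituted alkenyl group), together with the imidazolidinone-catalysed addition of alkenyltrifluoroborates to enals.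

**Step 12**
Reactants: 19 ethyl (5Z,9E,13R)-2-(diethoxyphosphoryl)-6,10-dimethyl-13-(6-methylhepta-1,5-dien-2-yl)-15-oxopentadeca-5,9-dienoate
Product: 20 ethyl (1E,4R,7E,11Z)-7,11-dimethyl-4-(6-methylhepta-1,5-dien-2-yl)cyclotetradeca-1,7,11-triene-1-carboxylate
Conditions: LiCl, DBU, MeCN, rt, syringe-pump addition to 2 mM
Reagents that add atoms: none
Why: Intramolecular Horner–Wadsworth–Emmons olefination (Masamune–Roush conditions, high dilution) of an α-alkyl phosphonoacetate with an aliphatic aldehyde gives the (E)-enoate (ring CH2 trans to CO2Et), which is the geometry the target needs, and the stereocentre is β to the aldehyde and cannot epimerise.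

**Step 13**
Reactants: 20 ethyl (1E,4R,7E,11Z)-7,11-dimethyl-4-(6-methylhepta-1,5-dien-2-yl)cyclotetradeca-1,7,11-triene-1-carboxylate
Product: 21 [(1E,4R,7E,11Z)-7,11-dimethyl-4-(6-methylhepta-1,5-dien-2-yl)cyclotetradeca-1,7,11-trien-1-yl]methanol (CNP0217603.1)
Conditions: DIBAL-H (2.5 equiv), CH2Cl2, −78 °C; Rochelle salt
Reagents that add atoms: none
Why: DIBAL-H 1,2-reduction of the α,β-unsaturated ester gives the allylic alcohol, and no other group in 20 is reducible.

**Compound list**
1 | neryl acetate, (2Z)-3,7-dimethylocta-2,6-dien-1-yl acetate | CC(C)=CCC/C(C)=C\COC(C)=O | starting material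
2 | (2Z,6E)-8-hydroxy-3,7-dimethylocta-2,6-dien-1-yl acetate | OC/C(C)=C/CC/C(C)=C\COC(C)=O | intermediate
3 | (2Z,6E)-8-bromo-3,7-dimethylocta-2,6-dien-1-yl acetate | BrC/C(C)=C/CC/C(C)=C\COC(C)=O | intermediate
4 | (2Z,6E)-3,7-dimethylundeca-2,6,10-trien-1-yl acetate | C=CCC/C(C)=C/CC/C(C)=C\COC(C)=O | intermediate (not isolated)
5 | (2Z,6E)-3,7-dimethylundeca-2,6,10-trien-1-ol | C=CCC/C(C)=C/CC/C(C)=C\CO | intermediate
6 | (2Z,6E)-1-bromo-3,7-dimethylundeca-2,6,10-triene | C=CCC/C(C)=C/CC/C(C)=C\CBr | intermediate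
7 | [(3Z,7E)-4,8-dimethyldodeca-3,7,11-trien-1-yl](phenyl)sulfane | C=CCC/C(C)=C/CC/C(C)=C\CCSc1ccccc1 | intermediate
8 | [(3Z,7E)-4,8-dimethyldodeca-3,7,11-trien-1-yl](methyl)(phenyl)sulfonium iodide | C=CCC/C(C)=C/CC/C(C)=C\CC[S+](C)c1ccccc1.[I-] | intermediate (not isolated)
9 | (3Z,7E)-1-iodo-4,8-dimethyldodeca-3,7,11-triene | C=CCC/C(C)=C/CC/C(C)=C\CCI | intermediate
10 | triethyl phosphonoacetate | CCOC(=O)CP(=O)(OCC)OCC | starting material
11 | sodium salt of triethyl phosphonoacetate | [Na+].CCOC(=O)[CH-]P(=O)(OCC)OCC | intermediate (not isolated)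
12 | ethyl (5Z,9E)-2-(diethoxyphosphoryl)-6,10-dimethyltetradeca-5,9,13-trienoate | C=CCC/C(C)=C/CC/C(C)=C\CCC(C(=O)OCC)P(=O)(OCC)OCC | intermediate
13 | ethyl (5Z,9E,13E)-2-(diethoxyphosphoryl)-6,10-dimethyl-15-oxopentadeca-5,9,13-trienoate | O=C/C=C/CC/C(C)=C/CC/C(C)=C\CCC(C(=O)OCC)P(=O)(OCC)OCC | intermediate
14 | 6-methylhept-5-en-2-one | CC(=O)CCC=C(C)C | starting material
15 | N'-[(2E)-6-methylhept-5-en-2-ylidene]-2,4,6-tri(propan-2-yl)benzenesulfonohydrazide | C/C(CCC=C(C)C)=N\NS(=O)(=O)c1c(C(C)C)cc(C(C)C)cc1C(C)C | intermediate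
16 | (6-methylhepta-1,5-dien-2-yl)lithium | [Li]C(=C)CCC=C(C)C | intermediate (not isolated)
17 | lithium triisopropoxy(6-methylhepta-1,5-dien-2-yl)borate | [Li+].C=C(CCC=C(C)C)[B-](OC(C)C)(OC(C)C)OC(C)C | intermediate (not isolated)
18 | (6-methylhepta-1,5-dien-2-yl)boronic acid | C=C(CCC=C(C)C)B(O)O | intermediate
19 | ethyl (5Z,9E,13R)-2-(diethoxyphosphoryl)-6,10-dimethyl-13-(6-methylhepta-1,5-dien-2-yl)-15-oxopentadeca-5,9-dienoate | O=CC[C@H](C(=C)CCC=C(C)C)CC/C(C)=C/CC/C(C)=C\CCC(C(=O)OCC)P(=O)(OCC)OCC | intermediate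
20 | ethyl (1E,4R,7E,11Z)-7,11-dimethyl-4-(6-methylhepta-1,5-dien-2-yl)cyclotetradeca-1,7,11-triene-1-carboxylate | C=C(CCC=C(C)C)[C@H]1C/C=C(/C(=O)OCC)CC/C=C(/C)CC/C=C(\C)CC1 | intermediate
21 | [(1E,4R,7E,11Z)-7,11-dimethyl-4-(6-methylhepta-1,5-dien-2-yl)cyclotetradeca-1,7,11-trien-1-yl]methanol | C=C(CCC=C(C)C)[C@H]1C/C=C(/CO)CC/C=C(/C)CC/C=C(\C)CC1 | target

**Totals**
Total step count: 13. Longest linear sequence: 11 steps (steps 1–8 and 11–13); steps 9–10 make the boronic acid.

**Three steps most likely to fail**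

Step 11 (the new conjugate alkenylation). It may fail through no turnover, a parasitic N,O-acetal of the phenol arm, protodeboronation or low ee. The fallback sets out from enal 13 and comes back at macrocycle 20, using the known amine-catalysed Michael addition of a nitroalkane as an acyl-anion equivalent. The nitroalkane 5-methyl-1-nitrohex-4-ene F1 is made from 6-bromo-2-methylhex-2-ene and NaNO2 in DMF. Its addition to 13 under (S)-α,α-diphenylprolinol trimethylsilyl ether and PhCO2H in MeOH attacks the same Re face and gives the γ-nitro aldehyde ethyl (5Z,9E,13R)-2-(diethoxyphosphoryl)-6,10,18-trimethyl-14-nitro-13-(2-oxoethyl)nonadeca-5,9,17-trienoate F2 (mixture at the nitro carbon). The conditions of step 12 close it to ethyl (1E,4R,7E,11Z)-7,11-dimethyl-4-(5-methyl-1-nitrohex-4-en-1-yl)cyclotetradeca-1,7,11-triene-1-carboxylate F3. A Nef reaction (NaOMe, then buffered aqueous TiCl3) gives the ketone ethyl (1E,4R,7E,11Z)-7,11-dimethyl-4-(5-methylhex-4-enoyl)cyclotetradeca-1,7,11-triene-1-carboxylate F4. Non-basic Takai–Lombardo methylenation (Zn, CH2Br2, TiCl4, THF, 0 °C) then gives 20 without epimerising the α-stereocentre or touching the ester.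

Step 12 (macrocyclisation). It may give oligomers or a poor E/Z ratio. The fallback sets out from iodide 9 and comes back at 20, closing the ring at C4–C5 by cross-coupling so that the enoate geometry is fixed before ring closure. Cross-metathesis of 9 with crotonaldehyde gives (2E,6E,10Z)-13-iodo-6,10-dimethyltrideca-2,6,10-trienal F5. The step-11 alkenylation with 18 gives (3R,6E,10Z)-13-iodo-6,10-dimethyl-3-(6-methylhepta-1,5-dien-2-yl)trideca-6,10-dienal F6. Wittig reaction with ethyl bromo(triphenylphosphoranylidene)acetate gives the (Z)-α-bromo enoate ethyl (2Z,5R,8E,12Z)-2-bromo-15-iodo-8,12-dimethyl-5-(6-methylhepta-1,5-dien-2-yl)pentadeca-2,8,12-trienoate F7. Zinc insertion into the C–I bond (Zn, LiCl, THF) and an intramolecular Pd-catalysed sp3–sp2 Negishi coupling at high dilution then give 20 with retention of the alkene geometry.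

Step 10 (Shapiro borylation). The α-branched alkenylboronic acid may protodeboronate or oligomerise on isolation. The fallback sets out from ketone 14 and comes back at 18. Kinetic enolisation and triflation (LDA, PhNTf2, THF, −78 °C) give 6-methylhepta-1,5-dien-2-yl trifluoromethanesulfonate F8. Miyaura borylation (B2pin2, PdCl2(PPh3)2, PPh3, KOPh, toluene, 50 °C) gives the storable pinacol ester 4,4,5,5-tetramethyl-2-(6-methylhepta-1,5-dien-2-yl)-1,3,2-dioxaborolane F9. This is cleaved to 18 with NaIO4/NH4OAc in aqueous acetone just before step 11.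

**Further compounds**
F1 | step 11 | 5-methyl-1-nitrohex-4-ene | CC(C)=CCCC[N+](=O)[O-]
F2 | step 11 | ethyl (5Z,9E,13R)-2-(diethoxyphosphoryl)-6,10,18-trimethyl-14-nitro-13-(2-oxoethyl)nonadeca-5,9,17-trienoate | O=CC[C@H](C(CCC=C(C)C)[N+](=O)[O-])CC/C(C)=C/CC/C(C)=C\CCC(C(=O)OCC)P(=O)(OCC)OCC
F3 | step 11 | ethyl (1E,4R,7E,11Z)-7,11-dimethyl-4-(5-methyl-1-nitrohex-4-en-1-yl)cyclotetradeca-1,7,11-triene-1-carboxylate | CC(C)=CCCC([N+](=O)[O-])[C@H]1C/C=C(/C(=O)OCC)CC/C=C(/C)CC/C=C(\C)CC1
F4 | step 11 | ethyl (1E,4R,7E,11Z)-7,11-dimethyl-4-(5-methylhex-4-enoyl)cyclotetradeca-1,7,11-triene-1-carboxylate | CC(C)=CCCC(=O)[C@H]1C/C=C(/C(=O)OCC)CC/C=C(/C)CC/C=C(\C)CC1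
F5 | step 12 | (2E,6E,10Z)-13-iodo-6,10-dimethyltrideca-2,6,10-trienal | O=C/C=C/CC/C(C)=C/CC/C(C)=C\CCI
F6 | step 12 | (3R,6E,10Z)-13-iodo-6,10-dimethyl-3-(6-methylhepta-1,5-dien-2-yl)trideca-6,10-dienal | O=CC[C@H](C(=C)CCC=C(C)C)CC/C(C)=C/CC/C(C)=C\CCI
F7 | step 12 | ethyl (2Z,5R,8E,12Z)-2-bromo-15-iodo-8,12-dimethyl-5-(6-methylhepta-1,5-dien-2-yl)pentadeca-2,8,12-trienoate | CCOC(=O)/C(Br)=C/C[C@H](C(=C)CCC=C(C)C)CC/C(C)=C/CC/C(C)=C\CCI
F8 | step 10 | 6-methylhepta-1,5-dien-2-yl trifluoromethanesulfonate | C=C(CCC=C(C)C)OS(=O)(=O)C(F)(F)F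
F9 | step 10 | 4,4,5,5-tetramethyl-2-(6-methylhepta-1,5-dien-2-yl)-1,3,2-dioxaborolane | C=C(CCC=C(C)C)B1OC(C)(C)C(C)(C)O1
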